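## Retrosynthetic overview
1. Only one ring is made: the 18-membered macrocycle. It is closed last by C–O coupling of the ring C phenol oxygen with C5–H of a methoxy-p-quinone (ring D) generated in the same flask. This mirrors the phenol coupling that closes the marchantins in liverworts.
2. The open-chain tetraphenol comes from a dialdehyde by one double Baeyer–Villiger oxidation, a late "hydroxylation" of rings D and B.
3. The ring B–ring C ethano bridge comes from B-alkyl Suzuki coupling of an aryl bromide with 3-vinylphenol.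
4. The ring A–O–ring B ether comes from SNAr of the ring A phenoxide on 4-bromo-2-fluorobenzaldehyde. This has the same oxygen-to-ortho-carbon sense as the first coupling of two lunularin units.
5. The ring A–ring D bibenzyl comes from B-alkyl Suzuki coupling of 4-acetoxystyrene with 5-iodovanillin. All four six-membered rings are bought.

Assumption: the SMILES carries no stereodescriptor, the molecule has no stereocentre, and the cyclophane is taken as conformationally mobile, so there is no configuration to set.

Ring letters: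
- A is the p-phenylene ring.
- B is the trisubstituted ring carrying the free OH.
- C is the m-phenylene ring.
- D is the quinone ring.

Quinone numbering: C1=O lies between C2 (OMe) and C6 (CH2CH2 chain). C3 carries H, C4 is the second C=O, and C5 carries the aryloxy group in the target.

## Route

Step 1
Reactants: 1 3-hydroxybenzaldehyde
Product: 2 3-vinylphenol
Conditions: MePPh3Br (1.3 equiv), KOtBu (2.5 equiv), THF, 0 °C to rt, 3 h; aq NH4Cl; use within days (cold, trace BHT)
Reagents that add atoms: methyltriphenylphosphonium bromide, C[P+](c1ccccc1)(c1ccccc1)c1ccccc1.[Br-]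
Why: Wittig methylenation, in which the extra equivalent of base parks the phenol as its phenoxide and the non-enolisable aldehyde reacts cleanly with the unstabilised ylide.

Step 2
Reactants: 3 4-acetoxystyrene; 4 5-iodovanillin
Product: 6 4-hydroxy-3-[2-(4-hydroxyphenyl)ethyl]-5-methoxybenzaldehyde, via alkylborane 5 (not isolated)
Conditions: 3 (1.2 equiv), 9-BBN (1.15 equiv), THF, 0 °C to rt, 5 h; then 4 (1.0 equiv), PdCl2(dppf)·CH2Cl2 (3 mol %), 3 M aq NaOH (5 equiv), THF, 60 °C, 12 h; 1 M HCl work-up
Reagents that add atoms: none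
Why: Anti-Markovnikov hydroboration followed by B-alkyl Suzuki–Miyaura coupling gives the bibenzyl directly at the saturated level; unprotected 5-iodovanillin couples well in aqueous base, the styrene is kept in excess over 9-BBN so that no B–H remains to reduce the aldehyde, and the NaOH also saponifies the aryl acetate.

Step 3
Reactants: 6 4-hydroxy-3-[2-(4-hydroxyphenyl)ethyl]-5-methoxybenzaldehyde; 7 4-bromo-2-fluorobenzaldehyde
Product: 8 3-{2-[4-(5-bromo-2-formylphenoxy)phenyl]ethyl}-4-hydroxy-5-methoxybenzaldehyde
Conditions: 7 (1.0 equiv), K2CO3 (2.5 equiv), DMF (0.2 M), 110 °C, 10 h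
Reagents that add atoms: none
Why: SNAr at the ortho-formyl-activated C–F bond (fluoride leaves far faster than the para bromide), and only the ring A phenoxide reacts because the ring D phenoxide is a doubly ortho-substituted vinylogous carboxylate about 2.5 pKa units less basic.

Step 4
Reactants: 2 3-vinylphenol; 8 3-{2-[4-(5-bromo-2-formylphenoxy)phenyl]ethyl}-4-hydroxy-5-methoxybenzaldehyde
Product: 10 3-{2-[4-(2-formyl-5-[2-(3-hydroxyphenyl)ethyl]phenoxy)phenyl]ethyl}-4-hydroxy-5-methoxybenzaldehyde, via bis-boryl compound 9 (not isolated)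
Conditions: 2 (1.3 equiv), 9-BBN (2.6 equiv), THF, 0 °C to rt, 6 h; 3 M aq K3PO4 (4 equiv, destroys residual B–H); then 8 (1.0 equiv), PdCl2(dppf)·CH2Cl2 (5 mol %), DMF/THF, 50 °C, 12 h
Reagents that add atoms: none
Why: The first equivalent of 9-BBN silences the phenol as its borinate and the second hydroborates the vinyl group, after which B-alkyl Suzuki–Miyaura coupling occurs at a C–Br bond activated by the para formyl group, under a phosphate base that both aryl aldehydes tolerate.

Step 5
Reactants: 10 3-{2-[4-(2-formyl-5-[2-(3-hydroxyphenyl)ethyl]phenoxy)phenyl]ethyl}-4-hydroxy-5-methoxybenzaldehyde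
Product: 12 2-{2-[4-(2-hydroxy-5-[2-(3-hydroxyphenyl)ethyl]phenoxy)phenyl]ethyl}-6-methoxybenzene-1,4-diol, via bis-formate 11 (not isolated)
Conditions: mCPBA (2.4 equiv), CH2Cl2, 0 °C to rt, 8 h; aq Na2S2O3/NaHCO3 wash; then degassed MeOH, HCl (cat.), rt, 1 h, Ar
Reagents that add atoms: mCPBA (3-chloroperoxybenzoic acid), OOC(=O)c1cccc(Cl)c1
Why: Double Baeyer–Villiger (Dakin-type) oxidation, in which each formyl group sits on a ring with an ortho or para oxygen donor so aryl migrates in preference to hydride, the hydroquinone stays masked as its monoformate until the peracid is gone, and aryl formates methanolyse within minutes.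

Step 6
Reactants: 12 2-{2-[4-(2-hydroxy-5-[2-(3-hydroxyphenyl)ethyl]phenoxy)phenyl]ethyl}-6-methoxybenzene-1,4-diol
Product: 15 target macrocyclic methoxyquinone, via seco-quinone 13 (not isolated), via macrocyclic hydroquinone 14 (not isolated)
Conditions: 3,3',5,5'-tetra-tert-butyl-4,4'-diphenoquinone (DPQ, 2.2 equiv), Cs2CO3 (3 equiv), 4 Å MS, degassed DMF, rt, Ar; 12 added by syringe pump over 12 h (final 1 mM); AcOH quench
Reagents that add atoms: none
Why: Proposed new method: DPQ, a hindered oxidant inert to phenoxide addition, oxidises only the low-potential methoxyhydroquinone to 13 and leaves the two simple phenols alone; in 13 the OMe group turns C4=O into a vinylogous ester, so the O=C1–C6=C5 enone is the electrophile and the caesium phenoxide of ring C adds through oxygen at the unsubstituted C5; attack at C2 is degenerate because it only re-expels the better leaving group ArO–, and the ring B phenoxide could close only a strained 12-membered paracyclophane; tautomerisation to 14 and a second DPQ oxidation make the C–O bond irreversible and deliver the quinone oxidation level directly; the closest known reaction types are nucleophilic addition–reoxidation of quinones with amines, thiols and alcohols, laccase-type hydroquinone/nucleophile domino couplings, and phenoxide addition–elimination on haloquinones.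

## Compound list
1 | 3-hydroxybenzaldehyde | O=Cc1cccc(O)c1 | starting material
2 | 3-vinylphenol | C=Cc1cccc(O)c1 | intermediate
3 | 4-acetoxystyrene (4-ethenylphenyl acetate) | CC(=O)Oc1ccc(C=C)cc1 | starting material
4 | 5-iodovanillin (4-hydroxy-3-iodo-5-methoxybenzaldehyde) | COc1cc(C=O)cc(I)c1O | starting material
5 | 4-[2-(9-borabicyclo[3.3.1]nonan-9-yl)ethyl]phenyl acetate | CC(=O)Oc1ccc(CCB2C3CCCC2CCC3)cc1 | intermediate
6 | 4-hydroxy-3-[2-(4-hydroxyphenyl)ethyl]-5-methoxybenzaldehyde | COc1cc(C=O)cc(CCc2ccc(O)cc2)c1O | intermediate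
7 | 4-bromo-2-fluorobenzaldehyde | O=Cc1ccc(Br)cc1F | starting material
8 | 3-{2-[4-(5-bromo-2-formylphenoxy)phenyl]ethyl}-4-hydroxy-5-methoxybenzaldehyde | COc1cc(C=O)cc(CCc2ccc(Oc3cc(Br)ccc3C=O)cc2)c1O | intermediate
9 | 9-{2-[3-(9-borabicyclo[3.3.1]nonan-9-yloxy)phenyl]ethyl}-9-borabicyclo[3.3.1]nonane | C(Cc1cccc(OB2C3CCCC2CCC3)c1)B1C2CCCC1CCC2 | intermediate
10 | 3-{2-[4-(2-formyl-5-[2-(3-hydroxyphenyl)ethyl]phenoxy)phenyl]ethyl}-4-hydroxy-5-methoxybenzaldehyde | COc1cc(C=O)cc(CCc2ccc(Oc3cc(CCc4cccc(O)c4)ccc3C=O)cc2)c1O | intermediate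
11 | 3-{2-[4-(2-formyloxy-5-[2-(3-hydroxyphenyl)ethyl]phenoxy)phenyl]ethyl}-4-hydroxy-5-methoxyphenyl formate | COc1cc(OC=O)cc(CCc2ccc(Oc3cc(CCc4cccc(O)c4)ccc3OC=O)cc2)c1O | intermediate
12 | 2-{2-[4-(2-hydroxy-5-[2-(3-hydroxyphenyl)ethyl]phenoxy)phenyl]ethyl}-6-methoxybenzene-1,4-diol | COc1cc(O)cc(CCc2ccc(Oc3cc(CCc4cccc(O)c4)ccc3O)cc2)c1O | intermediate
13 | 2-{2-[4-(2-hydroxy-5-[2-(3-hydroxyphenyl)ethyl]phenoxy)phenyl]ethyl}-6-methoxy-1,4-benzoquinone | COC1=CC(=O)C=C(CCc2ccc(Oc3cc(CCc4cccc(O)c4)ccc3O)cc2)C1=O | intermediate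
14 | macrocyclic hydroquinone (target with ring D as the 1,4-diol) | COc1cc(O)c2c(CCc3ccc(cc3)Oc3cc(ccc3O)CCc3cccc(c3)O2)c1O | intermediate
15 | target: 18-membered bis(bibenzyl) diether with ring D as 2-methoxy-5-aryloxy-6-alkyl-1,4-benzoquinone and a free OH on ring B (achiral) | COC1=CC(=O)C2=C(CCc3ccc(cc3)Oc3cc(ccc3O)CCc3cccc(c3)O2)C1=O | target

## Count and risks
Total step count: 6. Longest linear sequence: 5 (steps 2, 3, 4, 5 and 6). Step 1 is a one-step side branch.

**Most likely to fail: step 6.**
- Possible failure modes are carbon attack by the ring C phenoxide, base-induced tautomerisation of the alkylquinone to a quinone methide, and oligomerisation.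
- The fallback gives the quinone a leaving group. Ring closure then becomes an addition–elimination that needs neither tautomerisation nor reoxidation.
- It sets out from 12. Ag2O in Et2O/acetone at rt gives 13, which is now isolated.
- Dry HCl in CHCl3 at 0 °C adds chloride at the same electronically favoured C5 to give the open-chain chlorohydroquinone F1.
- A short Ag2O oxidation gives the open-chain 5-chloroquinone F2.
- Slow addition of F2 to Cs2CO3 in DMF (1 mM, rt) closes the ring with loss of chloride and comes back to the route at 15.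

**Second: step 5.**
- Possible failure modes are peracid over-oxidation of the electron-rich ring D and partial hydride migration at the ring B aldehyde.
- The fallback separates the two oxygenations and carries the ring B aldehyde through the ring closure as a masked phenol. This also leaves only one nucleophilic phenol in the key step.
- It sets out from 10. A classical Dakin oxidation (H2O2 1.05 equiv, aq NaOH, THF, 0 °C, N2) touches only the p-hydroxybenzaldehyde and gives the formyl hydroquinone F3.
- Under the step 6 conditions F3 passes through the formyl seco-quinone F4 and the formyl macrocyclic hydroquinone F5 to the formyl macrocyclic quinone F6.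
- mCPBA in CH2Cl2 converts F6 into the macrocyclic aryl formate F7. The electron-poor quinone alkenes are inert to the electrophilic peracid.
- MeOH with catalytic HCl cleaves the formate and comes back to the route at 15.

**Third: step 4.**
- Possible failure modes are aldehyde reduction by boron hydride or alkylborane species, protodebromination, and a sluggish alkyl transfer from the O-borylated partner.
- The fallback replaces the organoborane coupling by sp2–sp2 vinylation and chemoselective hydrogenation.
- It sets out from 8 together with 2. A Heck reaction (Pd(OAc)2, P(o-tol)3, Et3N, DMF, 100 °C) gives the (E)-stilbene dialdehyde F8.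
- H2 (1 atm) over Pd/C poisoned with Ph2S in EtOAc saturates only the alkene, spares both aryl aldehydes, and comes back to the route at 10.

## Further compounds
F1 | step 6 | 3-chloro-2-{2-[4-(2-hydroxy-5-[2-(3-hydroxyphenyl)ethyl]phenoxy)phenyl]ethyl}-6-methoxybenzene-1,4-diol | COc1cc(O)c(Cl)c(CCc2ccc(Oc3cc(CCc4cccc(O)c4)ccc3O)cc2)c1O
F2 | step 6 | 5-chloro-6-{2-[4-(2-hydroxy-5-[2-(3-hydroxyphenyl)ethyl]phenoxy)phenyl]ethyl}-2-methoxy-1,4-benzoquinone | COC1=CC(=O)C(Cl)=C(CCc2ccc(Oc3cc(CCc4cccc(O)c4)ccc3O)cc2)C1=O
F3 | step 5 | 2-{4-[2-(2,5-dihydroxy-3-methoxyphenyl)ethyl]phenoxy}-4-[2-(3-hydroxyphenyl)ethyl]benzaldehyde | COc1cc(O)cc(CCc2ccc(Oc3cc(CCc4cccc(O)c4)ccc3C=O)cc2)c1O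
F4 | step 5 | 4-[2-(3-hydroxyphenyl)ethyl]-2-{4-[2-(5-methoxy-3,6-dioxocyclohexa-1,4-dien-1-yl)ethyl]phenoxy}benzaldehyde | COC1=CC(=O)C=C(CCc2ccc(Oc3cc(CCc4cccc(O)c4)ccc3C=O)cc2)C1=O
F5 | step 5 | macrocyclic hydroquinone with CHO in place of the ring B OH | COc1cc(O)c2c(CCc3ccc(cc3)Oc3cc(ccc3C=O)CCc3cccc(c3)O2)c1O
F6 | step 5 | macrocyclic quinone with CHO in place of the ring B OH | COC1=CC(=O)C2=C(CCc3ccc(cc3)Oc3cc(ccc3C=O)CCc3cccc(c3)O2)C1=O
F7 | step 5 | ring B O-formate of the target | COC1=CC(=O)C2=C(CCc3ccc(cc3)Oc3cc(ccc3OC=O)CCc3cccc(c3)O2)C1=O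
F8 | step 4 | 3-{2-[4-(2-formyl-5-[(E)-2-(3-hydroxyphenyl)ethenyl]phenoxy)phenyl]ethyl}-4-hydroxy-5-methoxybenzaldehyde | COc1cc(C=O)cc(CCc2ccc(Oc3cc(/C=C/c4cccc(O)c4)ccc3C=O)cc2)c1O
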